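The 2,2-dimethylpyran fused to ring B across O2'/C3' is disconnected to a free 2'-phenol and 3-methylbut-2-enal. Because C1' already carries C3 of ring C, C3' is the only open carbon ortho to O2'. A boron-templated ortho-condensation, loss of PhBO and oxa-6π electrocyclisation of the ortho-quinone methide therefore form C3'–C4'' and O2'–C2'' in one operation and can only give the angular chromene. The precursor is an open-chain (R)-2-aryl-3-aryloxypropyl acetate: ring A hangs on O1–C2 as a bis-silyl ether, O4' is silylated, O2' is free, and C4 is an acetoxymethyl group, which keeps C3 configurationally safe and cannot lactonise onto O2'.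

Key step: step 12

Remark: isoflavanone numbering is used (chromanone O1–C8a with ring A, aryl ring B primed, pyran atoms C2''–C4''); TIPS = triisopropylsilyl, TIPSO = triisopropylsilyloxy; the dioxaborin carbon of 20 forms as a mixture of epimers, which is irrelevant because it becomes sp2 in 21.

Step 1
Reactants: 1 2,4-dihydroxyphenylacetic acid
Product: 2 6-hydroxybenzofuran-2(3H)-one
Conditions: TsOH·H2O (cat.), toluene, reflux, Dean–Stark
Reagents that add atoms: none
Why: Acid-catalysed intramolecular esterification (lactonisation) can engage only the ortho hydroxyl in a five-membered ring, so O2' is masked as the lactone while the para hydroxyl (the future O4') stays free, which differentiates the two phenols without relying on selectivity.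

Step 2
Reactants: 2 6-hydroxybenzofuran-2(3H)-one
Product: 3 6-(TIPSO)benzofuran-2(3H)-one
Conditions: TIPSCl, imidazole, CH2Cl2/DMF, 0 °C to rt
Reagents that add atoms: chlorotriisopropylsilane, CC(C)[Si](Cl)(C(C)C)C(C)C
Why: Silyl ether formation on the only free phenol with a silyl chloride and imidazole is routine, and imidazole is too weak a base to enolise the lactone.

Step 3
Reactants: 3 6-(TIPSO)benzofuran-2(3H)-one
Product: 5 methyl 2-[2-(benzyloxy)-4-(TIPSO)phenyl]acetate, via hydroxy ester 4 (not isolated)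
Conditions: MeOH, Et3N (cat.), rt; evaporate below 30 °C; then BnBr, K2CO3, acetone, 50 °C
Reagents that add atoms: methanol, CO; benzyl bromide, BrCc1ccccc1
Why: Amine-catalysed transesterification of the aryl ester by methanol releases O2' as the phenol of 4, and Williamson etherification of that phenoxide with benzyl bromide under anhydrous carbonate conditions, well established for methyl 2-hydroxyphenylacetates, then caps it while the aryl silyl ether is untouched.

Step 4
Reactants: 5 methyl 2-[2-(benzyloxy)-4-(TIPSO)phenyl]acetate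
Product: 6 2-[2-(benzyloxy)-4-(TIPSO)phenyl]acetic acid
Conditions: LiOH·H2O, THF/H2O, 0 °C; then 1 M HCl to pH 3
Reagents that add atoms: lithium hydroxide, [Li+].[OH-]
Why: Saponification of an unhindered methyl arylacetate is fast at 0 °C, where the bulky triisopropylsilyl aryl ether should survive the brief exposure to hydroxide.

Step 5
Reactants: 6 2-[2-(benzyloxy)-4-(TIPSO)phenyl]acetic acid; 7 (R)-4-benzyloxazolidin-2-one
Product: 9 (R)-4-benzyl-3-{2-[2-(benzyloxy)-4-(TIPSO)phenyl]acetyl}oxazolidin-2-one, via mixed pivalic anhydride 8 (not isolated)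
Conditions: PivCl, Et3N, THF, −20 °C; then 7, LiCl, −20 °C to rt
Reagents that add atoms: none
Why: N-Acylation of the oxazolidinone through a mixed pivalic anhydride with LiCl and Et3N is a standard way to make acyl oxazolidinones without strong base, and it leaves the silyl and benzyl ethers alone.

Step 6
Reactants: 9 (R)-4-benzyl-3-{2-[2-(benzyloxy)-4-(TIPSO)phenyl]acetyl}oxazolidin-2-one; 10 benzyl chloromethyl ether
Product: 12 (R)-4-benzyl-3-{(S)-3-(benzyloxy)-2-[2-(benzyloxy)-4-(TIPSO)phenyl]propanoyl}oxazolidin-2-one, via titanium enolate 11 (not isolated)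
Conditions: TiCl4 (1.05 equiv), i-Pr2NEt (1.1 equiv), CH2Cl2, 0 °C; then 10 (freshly distilled, 2 equiv), 0 °C
Reagents that add atoms: none
Why: Oxazolidinone-directed (Evans-type) alkylation of the chelated Z chlorotitanium enolate with an alkoxymethyl chloride is a known, highly face-selective reaction in which the electrophile enters opposite the benzyl group of the auxiliary, so the (R)-auxiliary should set the new centre (the future C3) in the S configuration shown, with the benzyloxymethyl carbon becoming C4.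

Step 7
Reactants: 12 (R)-4-benzyl-3-{(S)-3-(benzyloxy)-2-[2-(benzyloxy)-4-(TIPSO)phenyl]propanoyl}oxazolidin-2-one
Product: 13 (R)-3-(benzyloxy)-2-[2-(benzyloxy)-4-(TIPSO)phenyl]propan-1-ol
Conditions: LiBH4, MeOH (2 equiv), THF, 0 °C
Reagents that add atoms: none
Why: Reductive cleavage of the imide with LiBH4 is a non-basic hydride reduction that releases the auxiliary and gives the primary alcohol without touching the α-aryl stereocentre, whose two oxygenated arms remain differentiated as benzyl ether and free hydroxyl.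

Step 8
Reactants: 14 phloroglucinol
Product: 15 3,5-bis(TIPSO)phenol
Conditions: TIPSCl (2 equiv), imidazole, DMF, 0 °C to rt; chromatographic separation
Reagents that add atoms: chlorotriisopropylsilane, CC(C)[Si](Cl)(C(C)C)C(C)C
Why: Statistical silylation of the threefold-symmetric triphenol with two equivalents of silyl chloride gives the bis-silyl ether as the main separable product, and under- or over-silylated material can be recycled.

Step 9
Reactants: 13 (R)-3-(benzyloxy)-2-[2-(benzyloxy)-4-(TIPSO)phenyl]propan-1-ol; 15 3,5-bis(TIPSO)phenol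
Product: 16 (S)-1-(benzyloxy)-3-[3,5-bis(TIPSO)phenoxy]-2-[2-(benzyloxy)-4-(TIPSO)phenyl]propane
Conditions: PPh3, DIAD, THF, 0 °C to rt
Reagents that add atoms: none
Why: Mitsunobu etherification of a primary alcohol with a phenol forms the O1–C2 bond under neutral conditions at a carbon that is not the stereocentre, and 13 carries neither a free phenol nor an acidic α-hydrogen that could divert the alkoxyphosphonium intermediate.

Step 10
Reactants: 16 (S)-1-(benzyloxy)-3-[3,5-bis(TIPSO)phenoxy]-2-[2-(benzyloxy)-4-(TIPSO)phenyl]propane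
Product: 17 (S)-3-[3,5-bis(TIPSO)phenoxy]-2-[2-hydroxy-4-(TIPSO)phenyl]propan-1-ol
Conditions: H2 (1 atm), 10% Pd/C, EtOAc, rt
Reagents that add atoms: none
Why: Catalytic hydrogenolysis removes the aryl and the alkyl benzyl ether together while aryl silyl ethers and the non-benzylic aryl alkyl ether are inert, and no alkene is present yet.

Step 11
Reactants: 17 (S)-3-[3,5-bis(TIPSO)phenoxy]-2-[2-hydroxy-4-(TIPSO)phenyl]propan-1-ol
Product: 18 (R)-3-[3,5-bis(TIPSO)phenoxy]-2-[2-hydroxy-4-(TIPSO)phenyl]propyl acetate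
Conditions: vinyl acetate, immobilised Candida antarctica lipase B (Novozym 435), MTBE, 40 °C
Reagents that add atoms: vinyl acetate, CC(=O)OC=C
Why: Lipase-catalysed transesterification with vinyl acetate acylates primary aliphatic alcohols but not phenols, so the hydroxymethyl arm is capped and O2' stays free without any base that could move a silyl group.

Step 12
Reactants: 18 (R)-3-[3,5-bis(TIPSO)phenoxy]-2-[2-hydroxy-4-(TIPSO)phenyl]propyl acetate; 19 3-methylbut-2-enal
Product: 22 (R)-3-[3,5-bis(TIPSO)phenoxy]-2-[2,2-dimethyl-5-(TIPSO)-2H-chromen-8-yl]propyl acetate, via benzodioxaborin 20 (not isolated), via ortho-quinone methide 21 (not isolated)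
Conditions: PhB(OH)2 (1.2 equiv), 19 (2.5 equiv), AcOH, toluene, reflux, Dean–Stark
Reagents that add atoms: none
Why: PhB(OH)2 esterifies O2' and the aldehyde oxygen, and the aryloxyboron species delivers the aldehyde carbon intramolecularly to C3' (boron-templated ortho-hydroxyalkylation) to give the 4H-1,3,2-benzodioxaborin 20. On further heating 20 loses PhBO in a retro-hetero-Diels–Alder step to give the ortho-quinone methide 21, whose dienone oxygen and 2-methylpropenyl terminus close by thermal disrotatory oxa-6π electrocyclisation, forming O2'–C2'' after C3'–C4'' and re-aromatising ring B. The closest known reaction type is the phenylboronic acid-mediated condensation of phenols with α,β-unsaturated aldehydes to 2H-chromenes. The pyran ring is closed as a 6-membered ring by this pericyclic step, and no stereocentre is created, since the dioxaborin carbon becomes sp2 and the existing centre has no adjacent carbonyl at this stage. The required selectivity is exclusive closure on O2' at C3', secured by O2' being the only free phenol, by the boron tether that allows only ortho attack, and by the substituent on C1'; the acetate keeps the primary hydroxyl from binding boron, and a carboxyl group at C4, which would lactonise onto O2', is deliberately absent.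

Step 13
Reactants: 22 (R)-3-[3,5-bis(TIPSO)phenoxy]-2-[2,2-dimethyl-5-(TIPSO)-2H-chromen-8-yl]propyl acetate
Product: 23 (S)-3-[3,5-bis(TIPSO)phenoxy]-2-[2,2-dimethyl-5-(TIPSO)-2H-chromen-8-yl]propan-1-ol
Conditions: i-Bu2AlH (2.5 equiv), CH2Cl2, −78 °C; aqueous potassium sodium tartrate
Reagents that add atoms: none
Why: Hydride reduction of the acetate with i-Bu2AlH at low temperature liberates the primary alcohol without exposing the three base-sensitive aryl silyl ethers to alkoxide, and neither the chromene nor the stereocentre is affected.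

Step 14
Reactants: 23 (S)-3-[3,5-bis(TIPSO)phenoxy]-2-[2,2-dimethyl-5-(TIPSO)-2H-chromen-8-yl]propan-1-ol
Product: 25 (R)-3-[3,5-bis(TIPSO)phenoxy]-2-[2,2-dimethyl-5-(TIPSO)-2H-chromen-8-yl]propanoic acid, via aldehyde 24 (not isolated)
Conditions: TEMPO (cat.), PhI(OAc)2 (2.2 equiv), MeCN/CH2Cl2/H2O, 0 °C to rt
Reagents that add atoms: water, O
Why: Oxoammonium-mediated oxidation (catalytic TEMPO with PhI(OAc)2 in the presence of water) carries the primary alcohol through the aldehyde 24 and its hydrate directly to the acid under base-free conditions that are known to spare α-stereocentres and electron-rich alkenes.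

Step 15
Reactants: 25 (R)-3-[3,5-bis(TIPSO)phenoxy]-2-[2,2-dimethyl-5-(TIPSO)-2H-chromen-8-yl]propanoic acid
Product: 27 (R)-5,7-bis(TIPSO)-3-[2,2-dimethyl-5-(TIPSO)-2H-chromen-8-yl]chroman-4-one, via mixed trifluoroacetic anhydride 26 (not isolated)
Conditions: (CF3CO)2O (3 equiv), CH2Cl2 (0.02 M), 0 °C, short reaction time; aqueous NaHCO3 quench
Reagents that add atoms: none
Why: Intramolecular Friedel–Crafts acylation through the mixed trifluoroacetic anhydride closes the 6-membered ring C onto the strongly activated, symmetric ring A, whose two positions ortho to O1 are equivalent so that only one regioisomer can form, and the base-free medium avoids a ketene pathway that would scramble C3.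

Step 16
Reactants: 27 (R)-5,7-bis(TIPSO)-3-[2,2-dimethyl-5-(TIPSO)-2H-chromen-8-yl]chroman-4-one
Product: 28 (R)-5,7-dihydroxy-3-(5-hydroxy-2,2-dimethyl-2H-chromen-8-yl)chroman-4-one (CNP0268151.2)
Conditions: Bu4NF (3.5 equiv), AcOH (4 equiv), THF, 0 °C
Reagents that add atoms: none
Why: Fluoride-induced cleavage of the three aryl silyl ethers is fast, and buffering Bu4NF with acetic acid keeps phenoxide and enolate formation suppressed so that the enolisable C3 centre and the chromene survive.

Compound list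
1 | 2,4-dihydroxyphenylacetic acid | OC(=O)Cc1ccc(O)cc1O | starting material
2 | 6-hydroxybenzofuran-2(3H)-one | O=C1Cc2ccc(O)cc2O1 | intermediate
3 | 6-(triisopropylsilyloxy)benzofuran-2(3H)-one | O=C1Cc2ccc(O[Si](C(C)C)(C(C)C)C(C)C)cc2O1 | intermediate
4 | methyl 2-[2-hydroxy-4-(triisopropylsilyloxy)phenyl]acetate (not isolated) | COC(=O)Cc1ccc(O[Si](C(C)C)(C(C)C)C(C)C)cc1O | intermediate
5 | methyl 2-[2-(benzyloxy)-4-(triisopropylsilyloxy)phenyl]acetate | COC(=O)Cc1ccc(O[Si](C(C)C)(C(C)C)C(C)C)cc1OCc1ccccc1 | intermediate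
6 | 2-[2-(benzyloxy)-4-(triisopropylsilyloxy)phenyl]acetic acid | OC(=O)Cc1ccc(O[Si](C(C)C)(C(C)C)C(C)C)cc1OCc1ccccc1 | intermediate
7 | (R)-4-benzyloxazolidin-2-one | O=C1N[C@H](Cc2ccccc2)CO1 | starting material
8 | 2-[2-(benzyloxy)-4-(triisopropylsilyloxy)phenyl]acetic pivalic anhydride (not isolated) | CC(C)(C)C(=O)OC(=O)Cc1ccc(O[Si](C(C)C)(C(C)C)C(C)C)cc1OCc1ccccc1 | intermediate
9 | (R)-4-benzyl-3-{2-[2-(benzyloxy)-4-(triisopropylsilyloxy)phenyl]acetyl}oxazolidin-2-one | O=C(Cc1ccc(O[Si](C(C)C)(C(C)C)C(C)C)cc1OCc1ccccc1)N1[C@H](Cc2ccccc2)COC1=O | intermediate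
10 | benzyl chloromethyl ether | ClCOCc1ccccc1 | starting material
11 | trichlorotitanium (Z)-enolate of 9 (not isolated) | Cl[Ti](Cl)(Cl)O/C(=C\c1ccc(O[Si](C(C)C)(C(C)C)C(C)C)cc1OCc1ccccc1)N1[C@H](Cc2ccccc2)COC1=O | intermediate
12 | (R)-4-benzyl-3-{(S)-3-(benzyloxy)-2-[2-(benzyloxy)-4-(triisopropylsilyloxy)phenyl]propanoyl}oxazolidin-2-one | c1ccccc1COC[C@@H](C(=O)N1[C@H](Cc2ccccc2)COC1=O)c1ccc(O[Si](C(C)C)(C(C)C)C(C)C)cc1OCc1ccccc1 | intermediate
13 | (R)-3-(benzyloxy)-2-[2-(benzyloxy)-4-(triisopropylsilyloxy)phenyl]propan-1-ol | c1ccccc1COC[C@@H](CO)c1ccc(O[Si](C(C)C)(C(C)C)C(C)C)cc1OCc1ccccc1 | intermediate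
14 | phloroglucinol (benzene-1,3,5-triol) | Oc1cc(O)cc(O)c1 | starting material
15 | 3,5-bis(triisopropylsilyloxy)phenol | Oc1cc(O[Si](C(C)C)(C(C)C)C(C)C)cc(O[Si](C(C)C)(C(C)C)C(C)C)c1 | intermediate
16 | (S)-1-(benzyloxy)-3-[3,5-bis(triisopropylsilyloxy)phenoxy]-2-[2-(benzyloxy)-4-(triisopropylsilyloxy)phenyl]propane | c1ccccc1COC[C@@H](COc1cc(O[Si](C(C)C)(C(C)C)C(C)C)cc(O[Si](C(C)C)(C(C)C)C(C)C)c1)c1ccc(O[Si](C(C)C)(C(C)C)C(C)C)cc1OCc1ccccc1 | intermediate
17 | (S)-3-[3,5-bis(triisopropylsilyloxy)phenoxy]-2-[2-hydroxy-4-(triisopropylsilyloxy)phenyl]propan-1-ol | OC[C@@H](COc1cc(O[Si](C(C)C)(C(C)C)C(C)C)cc(O[Si](C(C)C)(C(C)C)C(C)C)c1)c1ccc(O[Si](C(C)C)(C(C)C)C(C)C)cc1O | intermediate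
18 | (R)-3-[3,5-bis(triisopropylsilyloxy)phenoxy]-2-[2-hydroxy-4-(triisopropylsilyloxy)phenyl]propyl acetate | CC(=O)OC[C@@H](COc1cc(O[Si](C(C)C)(C(C)C)C(C)C)cc(O[Si](C(C)C)(C(C)C)C(C)C)c1)c1ccc(O[Si](C(C)C)(C(C)C)C(C)C)cc1O | intermediate
19 | 3-methylbut-2-enal | CC(C)=CC=O | starting material
20 | (R)-3-[3,5-bis(triisopropylsilyloxy)phenoxy]-2-[4-(2-methylprop-1-enyl)-2-phenyl-5-(triisopropylsilyloxy)-4H-1,3,2-benzodioxaborin-8-yl]propyl acetate, both epimers at the dioxaborin carbon (not isolated) | CC(=O)OC[C@@H](COc1cc(O[Si](C(C)C)(C(C)C)C(C)C)cc(O[Si](C(C)C)(C(C)C)C(C)C)c1)c1ccc(O[Si](C(C)C)(C(C)C)C(C)C)c2C(C=C(C)C)OB(c3ccccc3)Oc12 | intermediate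
21 | (R)-3-[3,5-bis(triisopropylsilyloxy)phenoxy]-2-[5-(3-methylbut-2-enylidene)-6-oxo-4-(triisopropylsilyloxy)cyclohexa-1,3-dien-1-yl]propyl acetate, the ortho-quinone methide (not isolated) | CC(=O)OC[C@@H](COc1cc(O[Si](C(C)C)(C(C)C)C(C)C)cc(O[Si](C(C)C)(C(C)C)C(C)C)c1)C1=CC=C(O[Si](C(C)C)(C(C)C)C(C)C)C(=CC=C(C)C)C1=O | intermediate
22 | (R)-3-[3,5-bis(triisopropylsilyloxy)phenoxy]-2-[2,2-dimethyl-5-(triisopropylsilyloxy)-2H-chromen-8-yl]propyl acetate | CC(=O)OC[C@@H](COc1cc(O[Si](C(C)C)(C(C)C)C(C)C)cc(O[Si](C(C)C)(C(C)C)C(C)C)c1)c1ccc(O[Si](C(C)C)(C(C)C)C(C)C)c2C=CC(C)(C)Oc12 | intermediate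
23 | (S)-3-[3,5-bis(triisopropylsilyloxy)phenoxy]-2-[2,2-dimethyl-5-(triisopropylsilyloxy)-2H-chromen-8-yl]propan-1-ol | OC[C@@H](COc1cc(O[Si](C(C)C)(C(C)C)C(C)C)cc(O[Si](C(C)C)(C(C)C)C(C)C)c1)c1ccc(O[Si](C(C)C)(C(C)C)C(C)C)c2C=CC(C)(C)Oc12 | intermediate
24 | (R)-3-[3,5-bis(triisopropylsilyloxy)phenoxy]-2-[2,2-dimethyl-5-(triisopropylsilyloxy)-2H-chromen-8-yl]propanal (not isolated) | O=C[C@@H](COc1cc(O[Si](C(C)C)(C(C)C)C(C)C)cc(O[Si](C(C)C)(C(C)C)C(C)C)c1)c1ccc(O[Si](C(C)C)(C(C)C)C(C)C)c2C=CC(C)(C)Oc12 | intermediate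
25 | (R)-3-[3,5-bis(triisopropylsilyloxy)phenoxy]-2-[2,2-dimethyl-5-(triisopropylsilyloxy)-2H-chromen-8-yl]propanoic acid | OC(=O)[C@@H](COc1cc(O[Si](C(C)C)(C(C)C)C(C)C)cc(O[Si](C(C)C)(C(C)C)C(C)C)c1)c1ccc(O[Si](C(C)C)(C(C)C)C(C)C)c2C=CC(C)(C)Oc12 | intermediate
26 | mixed anhydride of acid 25 with trifluoroacetic acid, (R) at C3 (not isolated) | FC(F)(F)C(=O)OC(=O)[C@@H](COc1cc(O[Si](C(C)C)(C(C)C)C(C)C)cc(O[Si](C(C)C)(C(C)C)C(C)C)c1)c1ccc(O[Si](C(C)C)(C(C)C)C(C)C)c2C=CC(C)(C)Oc12 | intermediate
27 | (R)-5,7-bis(triisopropylsilyloxy)-3-[2,2-dimethyl-5-(triisopropylsilyloxy)-2H-chromen-8-yl]chroman-4-one | O=C1c2c(O[Si](C(C)C)(C(C)C)C(C)C)cc(O[Si](C(C)C)(C(C)C)C(C)C)cc2OC[C@H]1c1ccc(O[Si](C(C)C)(C(C)C)C(C)C)c2C=CC(C)(C)Oc12 | intermediate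
28 | (R)-5,7-dihydroxy-3-(5-hydroxy-2,2-dimethyl-2H-chromen-8-yl)chroman-4-one | CC1(C)C=Cc2c(O)ccc([C@@H]3COc4cc(O)cc(O)c4C3=O)c2O1 | target

Total step count: 16. Longest linear sequence: 15 steps (steps 1–7 and 9–16, from 1 to 28); step 8 is a one-step side branch.

Steps most likely to fail

Step 15. Three processes could spoil the closure: acid-induced cationic oligomerisation of the chromene double bond, sluggish acylation next to the bulky silyloxy group, and erosion of configuration at C3 by enolisation of the activated acid or of the product ketone in trifluoroacetic acid. The fallback separates activation from closure and avoids the mixed anhydride and added strong acid. It sets out from 25, which is converted with 1-chloro-N,N,2-trimethylprop-1-en-1-amine in CH2Cl2 at 0 °C, under neutral conditions, into (R)-3-[3,5-bis(triisopropylsilyloxy)phenoxy]-2-[2,2-dimethyl-5-(triisopropylsilyloxy)-2H-chromen-8-yl]propanoyl chloride F1. This is then cyclised by a solvent-promoted intramolecular Friedel–Crafts acylation in 1,1,1,3,3,3-hexafluoropropan-2-ol at rt without a Lewis acid (or, failing that, with SnCl4 in CH2Cl2 at −78 °C). The fallback returns to the route at 27.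

Step 12. Steric shielding of C3' by the neighbouring silyloxy group may slow the boron-directed ortho C–C bond formation, so that self-condensation of the aldehyde and thermal decomposition outrun the annulation. The fallback delivers the C5 unit through oxygen first and lets a sigmatropic shift make the C3'–C4'' bond. It sets out from 18, whose O2' is alkylated with 3-chloro-3-methylbut-1-yne (DBU, CuCl2 cat., MeCN, 0 °C) to give (R)-3-[3,5-bis(triisopropylsilyloxy)phenoxy]-2-[2-(2-methylbut-3-yn-2-yloxy)-4-(triisopropylsilyloxy)phenyl]propyl acetate F2. Heating F2 in xylene at about 140 °C should trigger the aromatic propargyl Claisen rearrangement to C3' (the only open ortho carbon), tautomerisation and a 1,5-hydrogen shift to the same ortho-quinone methide 21, which electrocyclises. The fallback returns to the route at 22.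

Step 11. The lipase may bind the bulky, tris-silylated substrate poorly, so that acyl transfer to the hydroxymethyl group stalls. The fallback over-acylates and then unmasks the phenol chemically. It sets out from 17, which is peracetylated (Ac2O, pyridine, DMAP cat., CH2Cl2, 0 °C) to (R)-2-[2-acetoxy-4-(triisopropylsilyloxy)phenyl]-3-[3,5-bis(triisopropylsilyloxy)phenoxy]propyl acetate F3. The aryl acetate of F3 is then removed selectively by aminolysis with pyrrolidine (1.1 equiv, THF, 0 °C), which is much faster for aryl than for alkyl acetates. The fallback returns to the route at 18.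

Further compounds
F1 | step 15 | (R)-3-[3,5-bis(triisopropylsilyloxy)phenoxy]-2-[2,2-dimethyl-5-(triisopropylsilyloxy)-2H-chromen-8-yl]propanoyl chloride | ClC(=O)[C@@H](COc1cc(O[Si](C(C)C)(C(C)C)C(C)C)cc(O[Si](C(C)C)(C(C)C)C(C)C)c1)c1ccc(O[Si](C(C)C)(C(C)C)C(C)C)c2C=CC(C)(C)Oc12
F2 | step 12 | (R)-3-[3,5-bis(triisopropylsilyloxy)phenoxy]-2-[2-(2-methylbut-3-yn-2-yloxy)-4-(triisopropylsilyloxy)phenyl]propyl acetate | CC(=O)OC[C@@H](COc1cc(O[Si](C(C)C)(C(C)C)C(C)C)cc(O[Si](C(C)C)(C(C)C)C(C)C)c1)c1ccc(O[Si](C(C)C)(C(C)C)C(C)C)cc1OC(C)(C)C#C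
F3 | step 11 | (R)-2-[2-acetoxy-4-(triisopropylsilyloxy)phenyl]-3-[3,5-bis(triisopropylsilyloxy)phenoxy]propyl acetate | CC(=O)OC[C@@H](COc1cc(O[Si](C(C)C)(C(C)C)C(C)C)cc(O[Si](C(C)C)(C(C)C)C(C)C)c1)c1ccc(O[Si](C(C)C)(C(C)C)C(C)C)cc1OC(C)=O
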